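**Retrosynthetic overview**
1. The target is a (3S)-isoflavan. Its two phenols (C7-OH, C3'-OH) are masked as benzyl ethers and C2 is traced back to an acetal carbon, so the route ends with an ionic reduction at C2 and a double hydrogenolysis.
2. The strategy rests on ring C. Cutting O1–C2 and C3–C4 splits its atoms O1–C2–C3–C4–C4a–C8a into the heterodiene O1=C8a–C4a=C4 (an ortho-quinone methide on ring A) and the alkene C2=C3, an (E)-enol ether carrying ring B on C3.
3. The methide is released from 4-benzyloxy-2-hydroxy-3-methoxybenzyl alcohol. This takes three steps from 2-methoxyresorcinol, with regiochemistry fixed by symmetry and by chelation of the 2-OH.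
4. The enol ether is made geometrically pure by Suzuki–Miyaura coupling of commercial (E)-2-ethoxyvinylboronate with the ring B bromide, which comes from syringol through a symmetric dibromide. O-ethyl replaces O-methyl because this group is lost at C2 anyway, and a methoxymethylene Wittig reaction would give an E/Z mixture.
5. Rings A and B are bought as arenes. Ring C is the only ring formed, in one step together with C3.

Key step: step 9

Assumption: the sense of induction of the binaphthyl catalyst on this substrate pair cannot be derived from precedent, so the (R)-catalyst is written and the equally available (S)-catalyst is used if a trial run shows that (R) favours the (3R) series.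

**Step 1**
Reactants: 1 2-methoxyresorcinol (2-methoxybenzene-1,3-diol)
Product: 3 2,4-dihydroxy-3-methoxybenzaldehyde, via iminium chloride 2 (not isolated)
Conditions: POCl3, DMF, MeCN, 0 °C → rt; then H2O, 50 °C
Reagents that add atoms: N,N-dimethylformamide, CN(C)C=O; water, O
Why: Vilsmeier–Haack formylation should give a single monoaldehyde, because C4 and C6 of the mirror-symmetric diol are equivalent (each ortho to one OH and para to the other) and the iminium group of 2 deactivates the ring against a second attack.

**Step 2**
Reactants: 3 2,4-dihydroxy-3-methoxybenzaldehyde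
Product: 4 4-(benzyloxy)-2-hydroxy-3-methoxybenzaldehyde
Conditions: BnBr (1.05 equiv), CsHCO3, MeCN, 80 °C
Reagents that add atoms: benzyl bromide, BrCc1ccccc1
Why: Williamson etherification under a weak base should alkylate only the acidic 4-OH para to the formyl group, because the 2-OH is held in a hydrogen bond to the carbonyl oxygen.

**Step 3**
Reactants: 4 4-(benzyloxy)-2-hydroxy-3-methoxybenzaldehyde
Product: 5 4-(benzyloxy)-2-hydroxy-3-methoxybenzyl alcohol
Conditions: NaBH4, THF/EtOH, 0 °C; pH 7 phosphate buffer
Reagents that add atoms: none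
Why: Borohydride reduction of the aldehyde is routine, and the cold, neutral work-up keeps the acid- and heat-sensitive salicyl alcohol from losing water too early.

**Step 4**
Reactants: 6 2,6-dimethoxyphenol (syringol)
Product: 7 2-(benzyloxy)-1,3-dimethoxybenzene
Conditions: BnBr, K2CO3, DMF, 50 °C
Reagents that add atoms: benzyl bromide, BrCc1ccccc1
Why: Williamson etherification marks the oxygen flanked by two methoxy groups as the future 3'-OH, with a group that leaves in the last step together with the C7 benzyl ether.

**Step 5**
Reactants: 7 2-(benzyloxy)-1,3-dimethoxybenzene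
Product: 8 3-(benzyloxy)-1,5-dibromo-2,4-dimethoxybenzene
Conditions: NBS (2.1 equiv), MeCN, 0 °C → rt, dark
Reagents that add atoms: N-bromosuccinimide, O=C1CCC(=O)N1Br
Why: In this electrophilic aromatic bromination each bromine should enter ortho to one methoxy group and para to the other, whereas the third free position is only para to the twisted benzyloxy oxygen, so the symmetric dibromide is expected.

**Step 6**
Reactants: 8 3-(benzyloxy)-1,5-dibromo-2,4-dimethoxybenzene
Product: 11 3-(benzyloxy)-5-bromo-2,4-dimethoxyphenol, via aryllithium 9 (not isolated), via lithium aryltrimethoxyborate 10 (not isolated)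
Conditions: n-BuLi (1.0 equiv), THF, −78 °C; B(OMe)3, −78 °C → rt; then AcOH, 30% H2O2, 0 °C → rt
Reagents that add atoms: hydrogen peroxide, OO
Why: Bromine–lithium exchange with one equivalent of n-BuLi on a symmetric dibromide can give only one monolithio species, and borylation followed by peroxide oxidation (1,2-aryl shift from boron to oxygen) puts the future 5'-oxygen in its place.

**Step 7**
Reactants: 11 3-(benzyloxy)-5-bromo-2,4-dimethoxyphenol
Product: 12 3-(benzyloxy)-1-bromo-2,4,5-trimethoxybenzene
Conditions: MeI, K2CO3, acetone, reflux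
Reagents that add atoms: iodomethane, CI
Why: Williamson methylation of the only free phenol completes the ring B oxygenation pattern (2',4',5'-OMe, 3'-OBn) with bromine at the future C1'.

**Step 8**
Reactants: 12 3-(benzyloxy)-1-bromo-2,4,5-trimethoxybenzene; 13 (E)-2-(2-ethoxyvinyl)-4,4,5,5-tetramethyl-1,3,2-dioxaborolane
Product: 14 3-(benzyloxy)-1-[(E)-2-ethoxyvinyl]-2,4,5-trimethoxybenzene
Conditions: 13 (1.3 equiv), Pd(OAc)2 (3 mol %), SPhos (6 mol %), K3PO4, 1,4-dioxane/H2O, 80 °C; chromatography on Et3N-washed silica
Reagents that add atoms: none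
Why: Suzuki–Miyaura coupling transfers the alkenyl group with retention of geometry, so the E configuration of the commercial boronate is carried into 14, and the basic medium leaves the enol ether intact.

**Step 9**
Reactants: 5 4-(benzyloxy)-2-hydroxy-3-methoxybenzyl alcohol; 14 3-(benzyloxy)-1-[(E)-2-ethoxyvinyl]-2,4,5-trimethoxybenzene
Product: 16 (2R,3S)-7-(benzyloxy)-3-[3-(benzyloxy)-2,4,5-trimethoxyphenyl]-2-ethoxy-8-methoxychroman, via ortho-quinone methide 15 (not isolated)
Conditions: (R)-3,3'-bis(2,4,6-triisopropylphenyl)-1,1'-binaphthyl-2,2'-diyl N-(trifluoromethylsulfonyl)phosphoramide (10 mol %), 4 Å MS, toluene, −30 °C; 5 (1.5 equiv) added by syringe pump over 6 h; Et3N quench at −30 °C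
Reagents that add atoms: none
Why: Proposed new method: the strong chiral acid protonates the benzylic hydroxyl of 5, water leaves with the push of the phenolic O1 and of the C7 benzyloxy group para to C4a, and methide 15 stays hydrogen-bonded or ion-paired through O1 to the phosphoramide anion, which lowers its LUMO. The aryl-bearing carbon of 14, the nucleophilic end of the enol ether, bonds to the methide CH2 (C3–C4) slightly ahead of the bond from O1 to the ethoxy-bearing carbon (O1–C2), so ring C is closed by a concerted but asynchronous inverse-demand hetero-Diels–Alder [4+2] addition, whose stepwise limit would be a 6-exo-trig capture of the oxocarbenium carbon by O1. The closest known reaction type is the chiral phosphoric acid catalysed [4+2] addition of in situ formed, C4-aryl ortho-quinone methides to enamides, vinylindoles or hydroxystyrenes; not yet shown is a methide with a bare CH2 terminus combined with a dienophile that offers the catalyst no hydrogen-bond donor. C3 is fixed by the enol ether face that meets C4, and since C4 and O1 are not stereogenic this face results from two preferences that must both be high, the shielding of one methide face by the 3,3'-aryl walls of the catalyst and the endo placing of the ethoxy group with ring B turned outward. C2 follows C3, because suprafacial addition turns the E geometry of 14 into the 2,3-trans relation. The step needs regioselectivity, given by the matched polarity of the two partners, and chemoselectivity over self-condensation of 15 and hydration of 14, given by slow addition of 5, low temperature and molecular sieves.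

**Step 10**
Reactants: 16 (2R,3S)-7-(benzyloxy)-3-[3-(benzyloxy)-2,4,5-trimethoxyphenyl]-2-ethoxy-8-methoxychroman
Product: 18 (3S)-7-(benzyloxy)-3-[3-(benzyloxy)-2,4,5-trimethoxyphenyl]-8-methoxychroman, via oxocarbenium ion 17 (not isolated)
Conditions: Et3SiH (10 equiv), BF3·OEt2 (1.5 equiv), CH2Cl2, −78 °C → −40 °C; sat. aq NaHCO3
Reagents that add atoms: none
Why: In this ionic hydrogenation of an acetal (silane/Lewis acid reduction) BF3 removes the exocyclic ethoxy group and the large excess of silane should capture ion 17 at C2 in the cold before it can lose H3, so C2 becomes CH2, the C3 centre is carried through, and the aryl benzyl ethers survive.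

**Step 11**
Reactants: 18 (3S)-7-(benzyloxy)-3-[3-(benzyloxy)-2,4,5-trimethoxyphenyl]-8-methoxychroman
Product: 19 (3S)-3-(3-hydroxy-2,4,5-trimethoxyphenyl)-8-methoxychroman-7-ol (CNP0201239.1)
Conditions: H2 (1 atm), 10% Pd/C, EtOAc/MeOH, rt
Reagents that add atoms: none
Why: Catalytic hydrogenolysis should cleave only the two O–CH2Ph bonds, because O1–C2 is not benzylic and C3 and C4 carry no heteroatom, so ring C and the (3S) centre stay intact.

**Compound list**
1 | 2-methoxyresorcinol | COc1c(O)cccc1O | starting material
2 | (2,4-dihydroxy-3-methoxybenzylidene)dimethyliminium chloride | COc1c(O)ccc(C=[N+](C)C)c1O.[Cl-] | intermediate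
3 | 2,4-dihydroxy-3-methoxybenzaldehyde | COc1c(O)ccc(C=O)c1O | intermediate
4 | 4-(benzyloxy)-2-hydroxy-3-methoxybenzaldehyde | COc1c(OCc2ccccc2)ccc(C=O)c1O | intermediate
5 | 4-(benzyloxy)-2-hydroxy-3-methoxybenzyl alcohol | OCc1ccc(OCc2ccccc2)c(OC)c1O | intermediate
6 | 2,6-dimethoxyphenol (syringol) | COc1cccc(OC)c1O | starting material
7 | 2-(benzyloxy)-1,3-dimethoxybenzene | COc1cccc(OC)c1OCc1ccccc1 | intermediate
8 | 3-(benzyloxy)-1,5-dibromo-2,4-dimethoxybenzene | COc1c(Br)cc(Br)c(OC)c1OCc1ccccc1 | intermediate
9 | [3-(benzyloxy)-5-bromo-2,4-dimethoxyphenyl]lithium | COc1c(Br)cc([Li])c(OC)c1OCc1ccccc1 | intermediate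
10 | lithium [3-(benzyloxy)-5-bromo-2,4-dimethoxyphenyl]trimethoxyborate | [Li+].CO[B-](OC)(OC)c1cc(Br)c(OC)c(OCc2ccccc2)c1OC | intermediate
11 | 3-(benzyloxy)-5-bromo-2,4-dimethoxyphenol | COc1c(O)cc(Br)c(OC)c1OCc1ccccc1 | intermediate
12 | 3-(benzyloxy)-1-bromo-2,4,5-trimethoxybenzene | COc1cc(Br)c(OC)c(OCc2ccccc2)c1OC | intermediate
13 | (E)-2-(2-ethoxyvinyl)-4,4,5,5-tetramethyl-1,3,2-dioxaborolane | CCO/C=C/B1OC(C)(C)C(C)(C)O1 | starting material
14 | 3-(benzyloxy)-1-[(E)-2-ethoxyvinyl]-2,4,5-trimethoxybenzene | CCO/C=C/c1cc(OC)c(OC)c(OCc2ccccc2)c1OC | intermediate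
15 | 3-(benzyloxy)-2-methoxy-6-methylidenecyclohexa-2,4-dien-1-one (ortho-quinone methide) | C=C1C=CC(OCc2ccccc2)=C(OC)C1=O | intermediate
16 | (2R,3S)-7-(benzyloxy)-3-[3-(benzyloxy)-2,4,5-trimethoxyphenyl]-2-ethoxy-8-methoxychroman (2,3-trans) | COc1cc([C@@H]2Cc3ccc(OCc4ccccc4)c(OC)c3O[C@H]2OCC)c(OC)c(OCc2ccccc2)c1OC | intermediate
17 | (3S)-7-(benzyloxy)-3-[3-(benzyloxy)-2,4,5-trimethoxyphenyl]-8-methoxy-3,4-dihydrochromen-1-ium ethoxytrifluoroborate | COc1cc([C@@H]2Cc3ccc(OCc4ccccc4)c(OC)c3[O+]=C2)c(OC)c(OCc2ccccc2)c1OC.CCO[B-](F)(F)F | intermediate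
18 | (3S)-7-(benzyloxy)-3-[3-(benzyloxy)-2,4,5-trimethoxyphenyl]-8-methoxychroman | COc1cc([C@H]2COc3c(ccc(OCc4ccccc4)c3OC)C2)c(OC)c(OCc2ccccc2)c1OC | intermediate
19 | (3S)-3-(3-hydroxy-2,4,5-trimethoxyphenyl)-8-methoxychroman-7-ol | COc1cc([C@H]2COc3c(ccc(O)c3OC)C2)c(OC)c(O)c1OC | target

**Step count**
- Total: 11 steps.
- Longest linear sequence: 8 steps (steps 4–11, from syringol).

**Steps most likely to fail**

1. Step 9.
   - What may go wrong: weak discrimination of the enol ether faces, since methide-face shielding and the endo preference must both be high. Acid-catalysed addition of water or of the hydroxyl groups of 5 across the enol ether is also possible. So are scrambling of the alkene geometry by reversible protonation and self-condensation of the methide.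
   - Fallback: it sets out from 5 and 14 and comes back at 16. The two partners are heated without any acid (toluene, sealed tube, 130–150 °C). This is the long-known thermal dehydration of salicyl alcohols to ortho-quinone methides with trapping by enol ethers.
   - Suprafacial addition should still give only the trans acetal, now as the racemate of 16 and its (2S,3R) mirror-image acetal F1.
   - The enantiomers are separated by preparative chromatography on a polysaccharide-based chiral stationary phase, and 16 goes on to step 10.

2. Step 10.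
   - What may go wrong: proton loss from C3 of the oxocarbenium ion followed by reprotonation, which erodes the enantiomeric purity. Competing cleavage of the endocyclic O1–C2 bond with reduction to a ring-opened ether is the second risk.
   - Fallback: it sets out from 16 and comes back at 18. The acetal is hydrolysed in a large excess of water (1 M HCl, THF, 0 °C) to the lactol (3S)-7-(benzyloxy)-3-[3-(benzyloxy)-2,4,5-trimethoxyphenyl]-8-methoxychroman-2-ol F2.
   - F2 is reduced at once through its ring-chain equilibrium (NaBH4, EtOH, 0 °C) to the phenol alcohol 3-(benzyloxy)-6-{(2S)-2-[3-(benzyloxy)-2,4,5-trimethoxyphenyl]-3-hydroxypropyl}-2-methoxyphenol F3.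
   - Mitsunobu etherification (PPh3, DIAD, THF, 0 °C) re-forms O1–C2 by SN2 displacement at the primary carbon without touching C3 and gives 18.

3. Step 8.
   - What may go wrong: protodeboronation of the alkoxyvinylboronate, slow oxidative addition to the electron-rich, ortho-substituted bromide, and hydrolysis of the enol ether during isolation.
   - Fallback: it sets out from 12 and comes back at 18. Bromine–lithium exchange (n-BuLi, THF, −78 °C) gives [3-(benzyloxy)-2,4,5-trimethoxyphenyl]lithium F4. DMF and a 1 M HCl work-up convert it into 3-(benzyloxy)-2,4,5-trimethoxybenzaldehyde F5.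
   - Wittig methoxymethylenation ((methoxymethyl)triphenylphosphonium chloride, KOt-Bu, THF, 0 °C) gives the methyl enol ether as a mixture of the (E)-isomer F6 and the (Z)-isomer F7, which is separated on base-washed silica.
   - F6 takes the place of 14 under the conditions of step 9 and should give the (2R,3S)-2-methoxy acetal F8. The conditions of step 10 then convert F8 into 18.

**Further compounds**
F1 | step 9 | (2S,3R)-7-(benzyloxy)-3-[3-(benzyloxy)-2,4,5-trimethoxyphenyl]-2-ethoxy-8-methoxychroman | COc1cc([C@H]2Cc3ccc(OCc4ccccc4)c(OC)c3O[C@@H]2OCC)c(OC)c(OCc2ccccc2)c1OC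
F2 | step 10 | (3S)-7-(benzyloxy)-3-[3-(benzyloxy)-2,4,5-trimethoxyphenyl]-8-methoxychroman-2-ol (anomer mixture) | COc1cc([C@@H]2Cc3ccc(OCc4ccccc4)c(OC)c3OC2O)c(OC)c(OCc2ccccc2)c1OC
F3 | step 10 | 3-(benzyloxy)-6-{(2S)-2-[3-(benzyloxy)-2,4,5-trimethoxyphenyl]-3-hydroxypropyl}-2-methoxyphenol | COc1cc([C@@H](CO)Cc2ccc(OCc3ccccc3)c(OC)c2O)c(OC)c(OCc2ccccc2)c1OC
F4 | step 8 | [3-(benzyloxy)-2,4,5-trimethoxyphenyl]lithium | [Li]c1cc(OC)c(OC)c(OCc2ccccc2)c1OC
F5 | step 8 | 3-(benzyloxy)-2,4,5-trimethoxybenzaldehyde | COc1cc(C=O)c(OC)c(OCc2ccccc2)c1OC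
F6 | step 8 | 3-(benzyloxy)-2,4,5-trimethoxy-1-[(E)-2-methoxyvinyl]benzene | CO/C=C/c1cc(OC)c(OC)c(OCc2ccccc2)c1OC
F7 | step 8 | 3-(benzyloxy)-2,4,5-trimethoxy-1-[(Z)-2-methoxyvinyl]benzene | CO/C=C\c1cc(OC)c(OC)c(OCc2ccccc2)c1OC
F8 | step 8 | (2R,3S)-7-(benzyloxy)-3-[3-(benzyloxy)-2,4,5-trimethoxyphenyl]-2,8-dimethoxychroman | COc1cc([C@@H]2Cc3ccc(OCc4ccccc4)c(OC)c3O[C@H]2OC)c(OC)c(OCc2ccccc2)c1OC
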